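## Retrosynthetic overview

1. Numbering used below: lactone O–C6, C7, C11(=C13H2), C12=O; C8 carries the acyloxy group, C10 the formyl carbon C14, C4 the acetoxymethyl carbon C15.
2. Ten-membered ring (formed last): ring-closing metathesis at C1=C10 between a terminal alkene and a 2-methylene aldehyde made by α-methylenation.
3. Lactone ring (formed first), C6–C7 bond with both stereocentres: chiral-phosphoric-acid-catalysed, lactone-forming allylboration of enal 7 with 2-(alkoxycarbonyl)allylboronate 14.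
4. Boronate 14 comes from 4,4-dimethoxybutanal and methyl propiolate (catalytic asymmetric alkynylation sets C8); enal 7 comes from but-2-yne-1,4-diol by directed anti-carbomagnesiation, which sets the C4=C5 geometry.
5. The side chain, (S)-2-methylbutanoic acid, comes from tiglic acid by asymmetric hydrogenation and is attached at C8 by esterification.

Assumption: the facial senses of (S,S)-ProPhenol/Me2Zn (step 4), (S)-TRIP (step 7; (R)-TRIP is taken to deliver allyl to the Re face of an aldehyde) and Ru(OAc)2[(S)-H8-BINAP] (step 9) are taken from their closest precedents, and the mirror-image catalyst is used wherever a sense proves opposite.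

## Route

Step 1
Reactants: 1 but-2-yne-1,4-diol
Product: 2 4-[(triethylsilyl)oxy]but-2-yn-1-ol
Conditions: TESCl (1 equiv), imidazole, 1 (3 equiv), THF/DMF, 0 °C
Reagents that add atoms: chlorotriethylsilane, CC[Si](Cl)(CC)CC
Why: Statistical monosilylation of the symmetric diol used in excess leaves one free hydroxyl to direct the next step, and no stereocentre is formed.

Step 2
Reactants: 2 4-[(triethylsilyl)oxy]but-2-yn-1-ol; 3 but-3-en-1-ylmagnesium bromide
Product: 6 (2E)-2-(but-3-en-1-yl)-4-[(triethylsilyl)oxy]but-2-en-1-yl acetate, via oxamagnesacycle 4 (not isolated), via allylic alcohol 5 (not isolated)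
Conditions: 3 (3 equiv), CuI (10 mol%), THF, −10 °C → rt; then MeOH (2.1 equiv), 0 °C; then Ac2O, DMAP (cat.), rt
Reagents that add atoms: acetic anhydride, CC(=O)OC(C)=O
Why: Hydroxyl-directed copper-catalysed anti-carbomagnesiation of a propargylic alcohol (Duboudin–Jousseaume type) puts the butenyl group on the alkyne carbon next to the free carbinol and magnesium on the other carbon inside a five-membered chelate, so protonation with methanol fixes the chain cis to CH2OSiEt3 (the ring-cis C4=C5 geometry of the target, 2E by CIP rules) and the magnesium alkoxide is acetylated in the same flask.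

Step 3
Reactants: 6 (2E)-2-(but-3-en-1-yl)-4-[(triethylsilyl)oxy]but-2-en-1-yl acetate
Product: 7 (2E)-2-(but-3-en-1-yl)-4-oxobut-2-en-1-yl acetate
Conditions: (COCl)2, DMSO, CH2Cl2, −78 → −40 °C; then Et3N, −78 → 0 °C
Reagents that add atoms: none
Why: Under Swern conditions a primary allylic triethylsilyl ether is converted directly into the aldehyde (oxidative desilylation) at low temperature, which leaves the acetate and the alkene geometry untouched.

Step 4
Reactants: 8 4,4-dimethoxybutanal; 9 methyl prop-2-ynoate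
Product: 10 methyl (4R)-4-hydroxy-7,7-dimethoxyhept-2-ynoate
Conditions: (S,S)-ProPhenol (10 mol%), Me2Zn (3 equiv), Ph3PO (20 mol%), toluene, 0 °C
Reagents that add atoms: none
Why: Zinc–ProPhenol-catalysed enantioselective alkynylation of an aliphatic aldehyde with methyl propiolate (Trost type) adds the zinc acetylide to one aldehyde face inside the dinuclear zinc pocket and sets C8 as R, the first stereocentre, from achiral inputs.

Step 5
Reactants: 10 methyl (4R)-4-hydroxy-7,7-dimethoxyhept-2-ynoate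
Product: 11 methyl (4R)-4-[(tert-butyldimethylsilyl)oxy]-7,7-dimethoxyhept-2-ynoate
Conditions: TBSCl, imidazole, DMF, rt
Reagents that add atoms: tert-butylchlorodimethylsilane, CC(C)(C)[Si](C)(C)Cl
Why: Standard silyl ether formation protects the propargylic alcohol so that it survives the hydride reagent of step 6 and cannot lactonise in step 7, with the configuration untouched.

Step 6
Reactants: 11 methyl (4R)-4-[(tert-butyldimethylsilyl)oxy]-7,7-dimethoxyhept-2-ynoate; 12 2-(iodomethyl)-4,4,5,5-tetramethyl-1,3,2-dioxaborolane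
Product: 14 methyl (2Z,4R)-4-[(tert-butyldimethylsilyl)oxy]-7,7-dimethoxy-2-[(4,4,5,5-tetramethyl-1,3,2-dioxaborolan-2-yl)methyl]hept-2-enoate, via alkenylalane 13 (not isolated)
Conditions: i-Bu2AlH (1.2 equiv), HMPA, MeCu (10 mol%, from MeLi and CuI), THF, −50 °C; then 12, −50 → 0 °C
Reagents that add atoms: none
Why: Copper-catalysed conjugate hydroalumination of the ynoate (Tsuda type) gives an α-aluminated enoate that is alkylated by the iodomethylboronate on the side of the β-hydrogen, which places the C8 chain cis to the ester and trans to CH2B as needed for an anti-selective allylboration, and C8 is not touched.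

Step 7
Reactants: 7 (2E)-2-(but-3-en-1-yl)-4-oxobut-2-en-1-yl acetate; 14 methyl (2Z,4R)-4-[(tert-butyldimethylsilyl)oxy]-7,7-dimethoxy-2-[(4,4,5,5-tetramethyl-1,3,2-dioxaborolan-2-yl)methyl]hept-2-enoate
Product: 16 (4S,5R)-5-[(1E)-2-(acetoxymethyl)hexa-1,5-dien-1-yl]-4-[(1R)-1-[(tert-butyldimethylsilyl)oxy]-4,4-dimethoxybutyl]-3-methylidenedihydrofuran-2(3H)-one, via borate ester 15 (not isolated)
Conditions: (S)-TRIP (10 mol%), 4 Å MS, toluene, −20 °C → rt; then CSA (10 mol%), rt
Reagents that add atoms: none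
Why: Proposed new method: a chiral phosphoric acid is expected to catalyse allylboration of the enal by the ester-deactivated, γ-substituted 2-(alkoxycarbonyl)allylboronate by hydrogen-bonding its P–OH to the pseudo-axial boronate oxygen (raising boron Lewis acidity) while P=O holds the formyl C–H, so that the Si face of 7 is attacked through a closed chair transition state with the C8 chain equatorial, giving the anti adduct with C6 (R) and C7 set under catalyst control over the modest bias of C8, after which acid-promoted lactonisation closes the trans α-methylene-γ-butyrolactone; the closest known reactions are the chiral-phosphoric-acid-catalysed allyl- and crotylboration of aldehydes with pinacol boronates and the achiral Brønsted- or Lewis-acid-catalysed lactone-forming allylboration with 2-(alkoxycarbonyl)allylboronates.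

Step 8
Reactants: 16 (4S,5R)-5-[(1E)-2-(acetoxymethyl)hexa-1,5-dien-1-yl]-4-[(1R)-1-[(tert-butyldimethylsilyl)oxy]-4,4-dimethoxybutyl]-3-methylidenedihydrofuran-2(3H)-one
Product: 17 (4R,5R)-5-[(1E)-2-(acetoxymethyl)hexa-1,5-dien-1-yl]-4-[(1R)-1-hydroxy-4,4-dimethoxybutyl]-3-methylidenedihydrofuran-2(3H)-one
Conditions: TBAF, AcOH (1:1), THF, 0 °C → rt
Reagents that add atoms: none
Why: Acetic-acid-buffered fluoride desilylation frees the C8 hydroxyl without acid strong enough to cyclise the γ-hydroxy acetal and without base strong enough to harm the acetate or the α-methylene lactone (the C7 descriptor changes from S to R only because the O–Si substituent is lost).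

Step 9
Reactants: 18 (2E)-2-methylbut-2-enoic acid (tiglic acid)
Product: 19 (2S)-2-methylbutanoic acid
Conditions: Ru(OAc)2[(S)-H8-BINAP] (0.5 mol%), H2 (4 atm), MeOH, rt
Reagents that add atoms: none
Why: Ruthenium–BINAP-type asymmetric hydrogenation of an α,β-unsaturated carboxylic acid (Noyori–Takaya type) adds hydrogen to one face of the carboxylate-bound alkene and sets the (S) centre of the side-chain acid.

Step 10
Reactants: 17 (4R,5R)-5-[(1E)-2-(acetoxymethyl)hexa-1,5-dien-1-yl]-4-[(1R)-1-hydroxy-4,4-dimethoxybutyl]-3-methylidenedihydrofuran-2(3H)-one; 19 (2S)-2-methylbutanoic acid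
Product: 20 (1R)-1-[(2R,3R)-2-[(1E)-2-(acetoxymethyl)hexa-1,5-dien-1-yl]-4-methylidene-5-oxooxolan-3-yl]-4,4-dimethoxybutyl (2S)-2-methylbutanoate
Conditions: DCC, DMAP (10 mol%), CH2Cl2, 0 °C → rt
Reagents that add atoms: none
Why: Steglich esterification acylates the secondary C8 alcohol without breaking its C–O bond and without epimerising the α-alkyl centre of the acid, so both configurations are retained.

Step 11
Reactants: 20 (1R)-1-[(2R,3R)-2-[(1E)-2-(acetoxymethyl)hexa-1,5-dien-1-yl]-4-methylidene-5-oxooxolan-3-yl]-4,4-dimethoxybutyl (2S)-2-methylbutanoate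
Product: 21 (1R)-1-[(2R,3R)-2-[(1E)-2-(acetoxymethyl)hexa-1,5-dien-1-yl]-4-methylidene-5-oxooxolan-3-yl]-4-oxobutyl (2S)-2-methylbutanoate
Conditions: PPTS (20 mol%), acetone/H2O (10:1), 50 °C
Reagents that add atoms: water, O
Why: Mild acid-catalysed acetal hydrolysis unmasks the C14 aldehyde while the esters, the lactone and the allylic acetate are stable.

Step 12
Reactants: 21 (1R)-1-[(2R,3R)-2-[(1E)-2-(acetoxymethyl)hexa-1,5-dien-1-yl]-4-methylidene-5-oxooxolan-3-yl]-4-oxobutyl (2S)-2-methylbutanoate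
Product: 22 (1R)-1-[(2R,3R)-2-[(1E)-2-(acetoxymethyl)hexa-1,5-dien-1-yl]-4-methylidene-5-oxooxolan-3-yl]-3-formylbut-3-en-1-yl (2S)-2-methylbutanoate
Conditions: 37% aq. CH2O, i-Pr2NH·TFA, THF, 60 °C
Reagents that add atoms: formaldehyde, C=O
Why: Amine-salt-catalysed α-methylenation of an aldehyde (Mannich condensation followed by β-elimination of the amine) installs the C10 methylidene needed for ring closure, the hindered amine does not add to the α-methylene lactone, and no stereocentre is formed or lost.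

Step 13
Reactants: 22 (1R)-1-[(2R,3R)-2-[(1E)-2-(acetoxymethyl)hexa-1,5-dien-1-yl]-4-methylidene-5-oxooxolan-3-yl]-3-formylbut-3-en-1-yl (2S)-2-methylbutanoate
Product: 23 [(3aR,4R,6E,10E,11aR)-10-(acetoxymethyl)-6-formyl-3-methylidene-2-oxo-2,3,3a,4,5,8,9,11a-octahydrocyclodeca[b]furan-4-yl] (2S)-2-methylbutanoate (CNP0230988.9)
Conditions: second-generation Hoveyda–Grubbs catalyst (15 mol%), 1,4-benzoquinone (30 mol%), toluene (1 mM), 80 °C
Reagents that add atoms: none
Why: Ring-closing metathesis initiates at the terminal alkene and closes onto the 2-substituted acrolein to give the trisubstituted enal of the ten-membered ring, whose ring-cis geometry (E by CIP rules, formyl trans to C2) is both the less strained ring alkene and the thermodynamically preferred enal geometry, while the α-methylene lactone and the trisubstituted C4=C5 alkene are poorer metathesis partners.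

## Compound list

1 | but-2-yne-1,4-diol | OCC#CCO | starting material
2 | 4-[(triethylsilyl)oxy]but-2-yn-1-ol | CC[Si](CC)(CC)OCC#CCO | intermediate
3 | but-3-en-1-ylmagnesium bromide | C=CCC[Mg]Br | starting material
4 | 4-(but-3-en-1-yl)-3-{[(triethylsilyl)oxy]methyl}-2,5-dihydro-1,2-oxamagnesole (C–Mg–O chelate from anti addition) | C=CCCC1=C(CO[Si](CC)(CC)CC)[Mg]OC1 | intermediate
5 | (2E)-2-(but-3-en-1-yl)-4-[(triethylsilyl)oxy]but-2-en-1-ol (present as its magnesium alkoxide) | C=CCC/C(CO)=C\CO[Si](CC)(CC)CC | intermediate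
6 | (2E)-2-(but-3-en-1-yl)-4-[(triethylsilyl)oxy]but-2-en-1-yl acetate | C=CCC/C(COC(C)=O)=C\CO[Si](CC)(CC)CC | intermediate
7 | (2E)-2-(but-3-en-1-yl)-4-oxobut-2-en-1-yl acetate | C=CCC/C(COC(C)=O)=C\C=O | intermediate
8 | 4,4-dimethoxybutanal | COC(OC)CCC=O | starting material
9 | methyl prop-2-ynoate | C#CC(=O)OC | starting material
10 | methyl (4R)-4-hydroxy-7,7-dimethoxyhept-2-ynoate | COC(=O)C#C[C@H](O)CCC(OC)OC | intermediate
11 | methyl (4R)-4-[(tert-butyldimethylsilyl)oxy]-7,7-dimethoxyhept-2-ynoate | COC(=O)C#C[C@H](O[Si](C)(C)C(C)(C)C)CCC(OC)OC | intermediate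
12 | 2-(iodomethyl)-4,4,5,5-tetramethyl-1,3,2-dioxaborolane | ICB1OC(C)(C)C(C)(C)O1 | starting material
13 | methyl (2E,4R)-2-[bis(2-methylpropyl)alumanyl]-4-[(tert-butyldimethylsilyl)oxy]-7,7-dimethoxyhept-2-enoate | COC(=O)/C([Al](CC(C)C)CC(C)C)=C\[C@H](O[Si](C)(C)C(C)(C)C)CCC(OC)OC | intermediate
14 | methyl (2Z,4R)-4-[(tert-butyldimethylsilyl)oxy]-7,7-dimethoxy-2-[(4,4,5,5-tetramethyl-1,3,2-dioxaborolan-2-yl)methyl]hept-2-enoate | COC(=O)/C(CB1OC(C)(C)C(C)(C)O1)=C\[C@H](O[Si](C)(C)C(C)(C)C)CCC(OC)OC | intermediate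
15 | methyl (3S,4R,5E)-6-(acetoxymethyl)-3-[(1R)-1-[(tert-butyldimethylsilyl)oxy]-4,4-dimethoxybutyl]-2-methylidene-4-[(4,4,5,5-tetramethyl-1,3,2-dioxaborolan-2-yl)oxy]deca-5,9-dienoate | COC(=O)C(=C)[C@@H]([C@H](OB1OC(C)(C)C(C)(C)O1)/C=C(/COC(C)=O)CCC=C)[C@H](O[Si](C)(C)C(C)(C)C)CCC(OC)OC | intermediate
16 | (4S,5R)-5-[(1E)-2-(acetoxymethyl)hexa-1,5-dien-1-yl]-4-[(1R)-1-[(tert-butyldimethylsilyl)oxy]-4,4-dimethoxybutyl]-3-methylidenedihydrofuran-2(3H)-one | C=C1C(=O)O[C@H](/C=C(/COC(C)=O)CCC=C)[C@H]1[C@H](O[Si](C)(C)C(C)(C)C)CCC(OC)OC | intermediate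
17 | (4R,5R)-5-[(1E)-2-(acetoxymethyl)hexa-1,5-dien-1-yl]-4-[(1R)-1-hydroxy-4,4-dimethoxybutyl]-3-methylidenedihydrofuran-2(3H)-one | C=C1C(=O)O[C@H](/C=C(/COC(C)=O)CCC=C)[C@H]1[C@H](O)CCC(OC)OC | intermediate
18 | (2E)-2-methylbut-2-enoic acid (tiglic acid) | C/C=C(\C)C(=O)O | starting material
19 | (2S)-2-methylbutanoic acid | OC(=O)[C@@H](C)CC | intermediate
20 | (1R)-1-[(2R,3R)-2-[(1E)-2-(acetoxymethyl)hexa-1,5-dien-1-yl]-4-methylidene-5-oxooxolan-3-yl]-4,4-dimethoxybutyl (2S)-2-methylbutanoate | C=C1C(=O)O[C@H](/C=C(/COC(C)=O)CCC=C)[C@H]1[C@H](OC(=O)[C@@H](C)CC)CCC(OC)OC | intermediate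
21 | (1R)-1-[(2R,3R)-2-[(1E)-2-(acetoxymethyl)hexa-1,5-dien-1-yl]-4-methylidene-5-oxooxolan-3-yl]-4-oxobutyl (2S)-2-methylbutanoate | C=C1C(=O)O[C@H](/C=C(/COC(C)=O)CCC=C)[C@H]1[C@H](OC(=O)[C@@H](C)CC)CCC=O | intermediate
22 | (1R)-1-[(2R,3R)-2-[(1E)-2-(acetoxymethyl)hexa-1,5-dien-1-yl]-4-methylidene-5-oxooxolan-3-yl]-3-formylbut-3-en-1-yl (2S)-2-methylbutanoate | C=C1C(=O)O[C@H](/C=C(/COC(C)=O)CCC=C)[C@H]1[C@H](OC(=O)[C@@H](C)CC)CC(=C)C=O | intermediate
23 | [(3aR,4R,6E,10E,11aR)-10-(acetoxymethyl)-6-formyl-3-methylidene-2-oxo-2,3,3a,4,5,8,9,11a-octahydrocyclodeca[b]furan-4-yl] (2S)-2-methylbutanoate | C=C1C(=O)O[C@@H]2/C=C(/COC(C)=O)CC/C=C(/C=O)C[C@@H](OC(=O)[C@@H](C)CC)[C@@H]12 | target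

## Step count and risks

Total step count: 13. Longest linear sequence: 9 steps (steps 1, 2, 3, 7, 8, 10, 11, 12, 13; the branch through steps 4, 5, 6 is equally long).

The three steps most likely to fail:

Step 7 (the proposed new reaction). The boronate is deactivated by its ester, the enal is β,β-disubstituted, and the catalyst must override the C8 stereocentre. The fallback sets out from 7 and 14 and drops catalyst control: the two are heated without any catalyst in toluene at 80 °C, the known thermal closed-transition-state allylboration of 2-(alkoxycarbonyl)allylboronates, in which the geometry of 14 still enforces the anti (trans-lactone) relationship and the facial choice rests on the resident C8 stereocentre. After aqueous work-up the anti hydroxy ester methyl (3S,4R,5E)-6-(acetoxymethyl)-3-[(1R)-1-[(tert-butyldimethylsilyl)oxy]-4,4-dimethoxybutyl]-4-hydroxy-2-methylidenedeca-5,9-dienoate F3 is separated by chromatography from its C6,C7 bis-epimer, the (3R,4S,5E) hydroxy ester F4, and F3 is lactonised with p-TsOH in CH2Cl2 at room temperature to give 16, where the route is rejoined.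

Step 13 (ring-closing metathesis). A trisubstituted enal must form in a ten-membered ring, and closure onto the lactone methylidene (eight-membered ring) or oligomerisation can compete. The fallback sets out from 21 and replaces metathesis by a Wittig macrocyclisation. α-Chlorination of the aldehyde (NCS, D,L-proline 10 mol%, CH2Cl2, 0 °C) gives (1R)-1-[(2R,3R)-2-[(1E)-2-(acetoxymethyl)hexa-1,5-dien-1-yl]-4-methylidene-5-oxooxolan-3-yl]-3-chloro-4-oxobutyl (2S)-2-methylbutanoate F5 (both C10 epimers, which converge later). Lemieux–Johnson cleavage of the terminal alkene (OsO4 cat., NaIO4, 2,6-lutidine, dioxane/H2O) gives the chloro dialdehyde (1R)-1-[(2R,3R)-2-[(1E)-2-(acetoxymethyl)-5-oxopent-1-en-1-yl]-4-methylidene-5-oxooxolan-3-yl]-3-chloro-4-oxobutyl (2S)-2-methylbutanoate F6. PPh3 in MeCN at 50 °C converts the α-chloro aldehyde into the α-formyl phosphonium chloride F7, and slow addition of F7 to Et3N in CH2Cl2 at high dilution lets the stabilised formyl ylide olefinate the C1 aldehyde to the (E)-enal, which is target 23 itself.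

Step 6 (one-pot hydroalumination and borylmethylation). The alkylation of the aluminated enoate must be efficient and must keep the C8 chain cis to the ester. The fallback sets out from 11 and builds the same alkene in three known operations. Syn hydrostannation (Bu3SnH, Pd(PPh3)4 cat., THF, 0 °C) gives methyl (2E,4R)-4-[(tert-butyldimethylsilyl)oxy]-7,7-dimethoxy-2-(tributylstannyl)hept-2-enoate F1. Iododestannylation with retention (I2, CH2Cl2, 0 °C) gives methyl (2E,4R)-4-[(tert-butyldimethylsilyl)oxy]-2-iodo-7,7-dimethoxyhept-2-enoate F2. Negishi coupling of F2 with the zinc reagent made from 12 and zinc dust (Pd(PPh3)4 cat., THF, rt) gives 14, where the route is rejoined.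

Further compounds

F1 | step 6 | methyl (2E,4R)-4-[(tert-butyldimethylsilyl)oxy]-7,7-dimethoxy-2-(tributylstannyl)hept-2-enoate | COC(=O)/C([Sn](CCCC)(CCCC)CCCC)=C\[C@H](O[Si](C)(C)C(C)(C)C)CCC(OC)OC
F2 | step 6 | methyl (2E,4R)-4-[(tert-butyldimethylsilyl)oxy]-2-iodo-7,7-dimethoxyhept-2-enoate | COC(=O)/C(I)=C\[C@H](O[Si](C)(C)C(C)(C)C)CCC(OC)OC
F3 | step 7 | methyl (3S,4R,5E)-6-(acetoxymethyl)-3-[(1R)-1-[(tert-butyldimethylsilyl)oxy]-4,4-dimethoxybutyl]-4-hydroxy-2-methylidenedeca-5,9-dienoate | COC(=O)C(=C)[C@@H]([C@H](O)/C=C(/COC(C)=O)CCC=C)[C@H](O[Si](C)(C)C(C)(C)C)CCC(OC)OC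
F4 | step 7 | methyl (3R,4S,5E)-6-(acetoxymethyl)-3-[(1R)-1-[(tert-butyldimethylsilyl)oxy]-4,4-dimethoxybutyl]-4-hydroxy-2-methylidenedeca-5,9-dienoate | COC(=O)C(=C)[C@H]([C@@H](O)/C=C(/COC(C)=O)CCC=C)[C@H](O[Si](C)(C)C(C)(C)C)CCC(OC)OC
F5 | step 13 | (1R)-1-[(2R,3R)-2-[(1E)-2-(acetoxymethyl)hexa-1,5-dien-1-yl]-4-methylidene-5-oxooxolan-3-yl]-3-chloro-4-oxobutyl (2S)-2-methylbutanoate | C=C1C(=O)O[C@H](/C=C(/COC(C)=O)CCC=C)[C@H]1[C@H](OC(=O)[C@@H](C)CC)CC(Cl)C=O
F6 | step 13 | (1R)-1-[(2R,3R)-2-[(1E)-2-(acetoxymethyl)-5-oxopent-1-en-1-yl]-4-methylidene-5-oxooxolan-3-yl]-3-chloro-4-oxobutyl (2S)-2-methylbutanoate | C=C1C(=O)O[C@H](/C=C(/COC(C)=O)CCC=O)[C@H]1[C@H](OC(=O)[C@@H](C)CC)CC(Cl)C=O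
F7 | step 13 | [(4R)-4-[(2R,3R)-2-[(1E)-2-(acetoxymethyl)-5-oxopent-1-en-1-yl]-4-methylidene-5-oxooxolan-3-yl]-4-{[(2S)-2-methylbutanoyl]oxy}-1-oxobutan-2-yl]triphenylphosphonium chloride | C=C1C(=O)O[C@H](/C=C(/COC(C)=O)CCC=O)[C@H]1[C@H](OC(=O)[C@@H](C)CC)CC(C=O)[P+](c1ccccc1)(c1ccccc1)c1ccccc1.[Cl-]
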